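Each heterocycle of dicitrinone G (C1, O2, C3, C4, C4a, C8a and the primed lactone ring) holds a C3–C4 bond. This bond joins a benzylic carbon, placed ortho to the ring carbon that carries C1, to a methyl carbinol. Both rings are therefore cut to an ortho-ethylbenzoate and acetaldehyde. The precursor is a C2-symmetric, C7–CH2–C7' bridged bis(6-ethylbenzoate) with four MOM-protected phenols. In one operation a chiral lithium amide deprotonates both ethyl groups, the carbanions add to acetaldehyde and both alkoxides lactonise. This creates two rings and C3, C4, C3' and C4'. Half-reduction of one lactone and acid unmasking then deliver the quinone methide half.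

Key step: step 7

Numbering: monocyclic arenes are numbered as benzoates (C1 carries the ester). Bicyclic compounds are numbered as isochromans, with primes for the half that stays a lactone.

Configuration: CIP analysis of the target gives 3R,4S,3'R,4'S. Both C3/C4 methyl pairs are trans and both halves have the same absolute sense. A C2-symmetric bis-lactone is therefore a valid intermediate. The halves differ only at C1, which is at the aldehyde level in the quinone methide half and at the acid level in the lactone half.

Design of the precursor:
- The methylene bridge is made on the free resorcinol, where C3 is the only open position and lies ortho to two hydroxyls. It is not made between two ether groups that shield that carbon.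
- The phenols are then carried as MOM ethers, so the last step needs only mild acid.
- The methyl esters are kept. They are small leaving groups for lactonisation, and each is flanked by two ortho substituents that protect it from the amide base.

Choice of enantiomer: the chiral amide has to direct acetaldehyde to the face of each carbanion that gives 4S; its two enantiomers are equally available, and a first run settles which is used.

Step 1
Reactants: 1 methyl orsellinate (methyl 2,4-dihydroxy-6-methylbenzoate)
Product: 2 methyl 2,4-bis(benzyloxy)-6-methylbenzoate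
Conditions: BnBr (2.5 equiv), K2CO3, DMF, 60 °C
Reagents that add atoms: benzyl bromide, BrCc1ccccc1
Why: Williamson etherification of both phenols is routine for orsellinates, and benzyl is chosen because it survives LiN(i-Pr)2 and POCl3/DMF and leaves in the same hydrogenation that later turns the formyl group into methyl.

Step 2
Reactants: 2 methyl 2,4-bis(benzyloxy)-6-methylbenzoate
Product: 4 methyl 2,4-bis(benzyloxy)-6-ethylbenzoate, via benzylic lithium species 3 (not isolated)
Conditions: LiN(i-Pr)2 (1.2 equiv), THF, −78 °C; MeI, −78 → 0 °C
Reagents that add atoms: iodomethane, CI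
Why: Lateral lithiation of an ortho-toluate gives the ester-stabilised benzylic anion, which is C-methylated by iodomethane, while the ring protons and the OCH2Ph groups are far less acidic toward this base at −78 °C.

Step 3
Reactants: 4 methyl 2,4-bis(benzyloxy)-6-ethylbenzoate
Product: 6 methyl 2,4-bis(benzyloxy)-6-ethyl-5-formylbenzoate, via aryl iminium chloride 5 (not isolated)
Conditions: POCl3, DMF, 0 → 70 °C; then ice-water
Reagents that add atoms: N,N-dimethylformamide, CN(C)C=O (formyl carbon); water, O (formyl oxygen)
Why: Vilsmeier–Haack formylation should attack C5, para to the C2 ether and ortho to the C4 ether, because C3 lies between two benzyloxy groups of which the C2 one is turned toward it by the ester, and the ester, twisted out of conjugation by its two ortho neighbours, deactivates the ring only weakly.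

Step 4
Reactants: 6 methyl 2,4-bis(benzyloxy)-6-ethyl-5-formylbenzoate
Product: 7 methyl 6-ethyl-2,4-dihydroxy-5-methylbenzoate
Conditions: H2 (3 bar), Pd/C (10 wt%), EtOAc–AcOH, cat. HCl, rt
Reagents that add atoms: none
Why: Catalytic hydrogenolysis removes both benzyl ethers and, with acid present, carries the aldehyde (now ortho and para to free hydroxyls) through the benzylic alcohol to the methyl group, a known reduction of hydroxybenzaldehydes over Pd/C.

Step 5
Reactants: 7 methyl 6-ethyl-2,4-dihydroxy-5-methylbenzoate (two molecules); 8 formaldehyde (as paraformaldehyde, half an equivalent per 7)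
Product: 10 dimethyl 3,3'-methylenebis(6-ethyl-2,4-dihydroxy-5-methylbenzoate), via 3-hydroxymethyl arene 9 (not isolated)
Conditions: (CH2O)n, cat. H2SO4, AcOH, 50 °C
Reagents that add atoms: none
Why: Acid-catalysed hydroxyalkylation followed by Friedel–Crafts benzylation, the reaction that gives methylenebisphenols, can occur only at C3, the single free ring position, and the deficit of formaldehyde drives the benzylic alcohol on to the diarylmethane.

Step 6
Reactants: 10 dimethyl 3,3'-methylenebis(6-ethyl-2,4-dihydroxy-5-methylbenzoate)
Product: 11 dimethyl 3,3'-methylenebis[6-ethyl-2,4-bis(methoxymethoxy)-5-methylbenzoate]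
Conditions: NaH (5 equiv), MOMCl (6 equiv), DMF, 0 °C → rt
Reagents that add atoms: chloromethyl methyl ether, COCCl
Why: O-alkylation of the four sodium phenoxides (Williamson type) gives MOM ethers, which tolerate lithium amides and i-Bu2AlH and later leave under mild acid.

Step 7
Reactants: 11 dimethyl 3,3'-methylenebis[6-ethyl-2,4-bis(methoxymethoxy)-5-methylbenzoate]; 12 acetaldehyde (freshly distilled, excess)
Product: 15 (3R,4S,3'R,4'S)-7,7'-methylenebis[6,8-bis(methoxymethoxy)-3,4,5-trimethylisochroman-1-one], via dilithiated bis(benzylic) dianion 13 (not isolated), via dilithium threo bis(alkoxide) 14 (not isolated)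
Conditions: C2-symmetric bis(1-phenylethyl)amine (2.6 equiv, enantiomer giving 4S,4'S), n-BuLi (2.5 equiv), THF, −78 °C; 11, −78 °C; MeCHO in THF, −78 → 0 °C; AcOH quench; amine recovered by citric acid wash
Reagents that add atoms: none
Why: Each ortho-ethyl CH2 is the terminus of an extended ester enolate, so the lithium amide removes one proton from each ethyl group of 11 to give dianion 13, whereas the bridge CH2 and the C5 methyls sit meta to the esters, gain no such stabilisation and stay untouched, and the doubly ortho-substituted esters resist attack by the bulky amide. The closest known reaction is the addition of ortho-toluate carbanions generated with chiral lithium amides to aldehydes, which gives 3,4-disubstituted dihydroisocoumarins, and here it runs twice on two arenes insulated by the bridge. Each planar carbanion stays bound to lithium that still carries the chiral secondary amine, and this aggregate decides which face of C4 and of C4' meets acetaldehyde, so these two centres are reagent-controlled. C3 and C3' are set relative to C4 and C4' in a lithium-bridged closed transition state in which the aldehyde methyl turns away from the C4 methyl and from the peri C5 methyl, which leads to threo alkoxide 14 and hence to trans lactones. Both rings close in the same mode, 6-exo-trig attack of the C3 alkoxide on the neighbouring ester carbonyl C1 with loss of methoxide. Because two independent additions occur on one molecule, an addition of the wrong sense ends mainly in the meso or cis-containing diastereomers, which chromatography and crystallisation remove, so the C2-symmetric product should be enriched beyond the selectivity of a single event.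

Step 8
Reactants: 15 (3R,4S,3'R,4'S)-7,7'-methylenebis[6,8-bis(methoxymethoxy)-3,4,5-trimethylisochroman-1-one]
Product: 17 (3R,4S)-7-{[(3R,4S)-1-hydroxy-6,8-bis(methoxymethoxy)-3,4,5-trimethylisochroman-7-yl]methyl}-6,8-bis(methoxymethoxy)-3,4,5-trimethylisochroman-1-one (C1 anomers), via aluminium hemiacetal 16 (not isolated)
Conditions: i-Bu2AlH (1.0 equiv, slow addition), CH2Cl2, −78 °C; then aq. KNaC4H4O6 (potassium sodium tartrate)
Reagents that add atoms: none
Why: Partial reduction of a lactone with i-Bu2AlH stops at the tetrahedral aluminium hemiacetal 16, which holds at −78 °C and gives the lactol on hydrolysis; the two lactones of 15 are homotopic, so attack at either gives the same compound, single reduction rests on stoichiometry and slow addition alone, recovered 15 is resubmitted, and the new C1 centre is erased in step 9.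

Step 9
Reactants: 17 lactone–lactol tetra-MOM ether
Product: 19 dicitrinone G, via tetraphenol lactol 18 (not isolated)
Conditions: TFA, CH2Cl2, H2O (5 vol%), 0 °C → rt
Reagents that add atoms: none
Why: Acid-catalysed acetal hydrolysis removes the four MOM groups, and the 8-hydroxy lactol 18 ionises at C1 to a benzylic oxocarbenium ion that loses the C8 phenolic proton, a dehydration known for 6,8-dihydroxyisochroman-1-ols of the citrinin type; every ring carbon is substituted, so the released formaldehyde finds no carbon to attack, and C3, C4, C3' and C4' carry no bond that ionises or enolises under these conditions.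

Compound list
1 | methyl orsellinate | COC(=O)c1c(C)cc(O)cc1O | starting material
2 | methyl 2,4-bis(benzyloxy)-6-methylbenzoate | COC(=O)c1c(C)cc(OCc2ccccc2)cc1OCc1ccccc1 | intermediate
3 | benzylic lithium species from 2 | [Li+].[CH2-]c1cc(OCc2ccccc2)cc(OCc2ccccc2)c1C(=O)OC | intermediate
4 | methyl 2,4-bis(benzyloxy)-6-ethylbenzoate | CCc1cc(OCc2ccccc2)cc(OCc2ccccc2)c1C(=O)OC | intermediate
5 | C5 aryl(dimethyl)iminium chloride from 4 | [Cl-].CCc1c(C=[N+](C)C)c(OCc2ccccc2)cc(OCc2ccccc2)c1C(=O)OC | intermediate
6 | methyl 2,4-bis(benzyloxy)-6-ethyl-5-formylbenzoate | CCc1c(C=O)c(OCc2ccccc2)cc(OCc2ccccc2)c1C(=O)OC | intermediate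
7 | methyl 6-ethyl-2,4-dihydroxy-5-methylbenzoate | CCc1c(C)c(O)cc(O)c1C(=O)OC | intermediate
8 | formaldehyde (used as paraformaldehyde) | C=O | starting material
9 | methyl 6-ethyl-2,4-dihydroxy-3-(hydroxymethyl)-5-methylbenzoate | CCc1c(C)c(O)c(CO)c(O)c1C(=O)OC | intermediate
10 | dimethyl 3,3'-methylenebis(6-ethyl-2,4-dihydroxy-5-methylbenzoate) | CCc1c(C)c(O)c(Cc2c(O)c(C)c(CC)c(C(=O)OC)c2O)c(O)c1C(=O)OC | intermediate
11 | dimethyl 3,3'-methylenebis[6-ethyl-2,4-bis(methoxymethoxy)-5-methylbenzoate] | CCc1c(C)c(OCOC)c(Cc2c(OCOC)c(C)c(CC)c(C(=O)OC)c2OCOC)c(OCOC)c1C(=O)OC | intermediate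
12 | acetaldehyde | CC=O | starting material
13 | dilithiated bis(benzylic) dianion of 11 | [Li+].[Li+].C[CH-]c1c(C)c(OCOC)c(Cc2c(OCOC)c(C)c([CH-]C)c(C(=O)OC)c2OCOC)c(OCOC)c1C(=O)OC | intermediate
14 | dilithium bis(alkoxide) of the bis[(2R,3S)-3-arylbutan-2-ol] diester | [Li+].[Li+].COC(=O)c1c(OCOC)c(Cc2c(OCOC)c(C)c([C@H](C)[C@@H](C)[O-])c(C(=O)OC)c2OCOC)c(OCOC)c(C)c1[C@H](C)[C@@H](C)[O-] | intermediate
15 | (3R,4S,3'R,4'S)-7,7'-methylenebis[6,8-bis(methoxymethoxy)-3,4,5-trimethylisochroman-1-one] | COCOc1c(C)c2c(c(OCOC)c1Cc1c(OCOC)c(C)c3c(c1OCOC)C(=O)O[C@H](C)[C@H]3C)C(=O)O[C@H](C)[C@H]2C | intermediate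
16 | diisobutylaluminium hemiacetal of 15 at C1 | COCOc1c(C)c2c(c(OCOC)c1Cc1c(OCOC)c(C)c3c(c1OCOC)C(=O)O[C@H](C)[C@H]3C)C(O[Al](CC(C)C)CC(C)C)O[C@H](C)[C@H]2C | intermediate
17 | lactone–lactol tetra-MOM ether (C1 anomers) | COCOc1c(C)c2c(c(OCOC)c1Cc1c(OCOC)c(C)c3c(c1OCOC)C(=O)O[C@H](C)[C@H]3C)C(O)O[C@H](C)[C@H]2C | intermediate
18 | tetraphenol lactone–lactol | Oc1c(C)c2c(c(O)c1Cc1c(O)c(C)c3c(c1O)C(=O)O[C@H](C)[C@H]3C)C(O)O[C@H](C)[C@H]2C | intermediate
19 | dicitrinone G (3R,4S,3'R,4'S; 8-oxo/6-hydroxy quinone methide tautomer) | CC1=C2C(=CO[C@H](C)[C@H]2C)C(=O)C(Cc2c(O)c(C)c3c(c2O)C(=O)O[C@H](C)[C@H]3C)=C1O | target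

Total step count: 9. Longest linear sequence: 9 steps, from methyl orsellinate.

Steps most likely to fail

1. Step 7.
What may go wrong:
- The second deprotonation may be incomplete.
- The many ether oxygens may compete with the chiral amine for lithium, which would lower facial selectivity.
- Threo selectivity may be only modest.
- All of these are multiplied over two events, so separating the stereoisomers could become impractical.

Fallback (aldol first, bridge afterwards), setting out from 7 and returning at 15. NaH/MOMCl converts 7 into methyl 6-ethyl-2,4-bis(methoxymethoxy)-5-methylbenzoate F1. The chiral-amide/acetaldehyde reaction on this monomer (amide enantiomer chosen for 4S) can give only four stereoisomers, and the trans lactone (3R,4S)-6,8-bis(methoxymethoxy)-3,4,5-trimethylisochroman-1-one F2 is purified from them. HCl in MeOH frees (3R,4S)-6,8-dihydroxy-3,4,5-trimethylisochroman-1-one F3, which can be recrystallised to raise its enantiomeric purity. Condensation with half an equivalent of formaldehyde, as in step 5, occurs at C7, the only free position. It gives (3R,4S,3'R,4'S)-7,7'-methylenebis(6,8-dihydroxy-3,4,5-trimethylisochroman-1-one) F4, with the heterochiral dimer removed at this stage. NaH/MOMCl then gives 15.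

2. Step 8.
What may go wrong:
- The two like termini are discriminated only by statistics.
- The aluminium hemiacetal may collapse early and over-reduction may follow.

Fallback (directed union of two monomeric halves, so that no like termini need to be told apart), setting out from 7 through F1 and F2 as above and returning at 19. One portion of F2 is reduced with a slight excess of i-Bu2AlH to (3R,4S)-6,8-bis(methoxymethoxy)-3,4,5-trimethylisochroman-1-ol F5. TFA/CH2Cl2/H2O turns this into the monomeric quinone methide (3R,4S)-6-hydroxy-3,4,5-trimethyl-3,4-dihydroisochromen-8-one F6. The other portion is deprotected to F3 and aminomethylated at C7 (Mannich reaction, aq. CH2O, Me2NH, EtOH) to (3R,4S)-7-[(dimethylamino)methyl]-6,8-dihydroxy-3,4,5-trimethylisochroman-1-one F7. Warming F7 with F6 in AcOH makes the amine leave as its acetate salt, so it cannot add to C1. This releases an ortho-quinone methide, which is intercepted at C7 of F6, the nucleophilic α-carbon of its vinylogous acid, to give 19.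

3. Step 3.
What may go wrong:
- Attack on the ester-bearing ring may be sluggish.
- Some attack may occur at C3.
- Benzyl groups may be lost in hot POCl3.

Fallback (halogenation and cross-coupling in place of formylation), setting out from 4 and returning at 7. NBS in MeCN at 0 °C in the dark gives methyl 2,4-bis(benzyloxy)-5-bromo-6-ethylbenzoate F8. Suzuki–Miyaura methylation (MeB(OH)2, Pd(OAc)2, SPhos, K3PO4, toluene–H2O, 100 °C) gives methyl 2,4-bis(benzyloxy)-6-ethyl-5-methylbenzoate F9. Hydrogenolysis (H2, Pd/C, EtOAc) then gives 7.

Further compounds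
F1 | step 7 | methyl 6-ethyl-2,4-bis(methoxymethoxy)-5-methylbenzoate | CCc1c(C)c(OCOC)cc(OCOC)c1C(=O)OC
F2 | step 7 | (3R,4S)-6,8-bis(methoxymethoxy)-3,4,5-trimethylisochroman-1-one | COCOc1c(C)c2c(c(OCOC)c1)C(=O)O[C@H](C)[C@H]2C
F3 | step 7 | (3R,4S)-6,8-dihydroxy-3,4,5-trimethylisochroman-1-one | Oc1c(C)c2c(c(O)c1)C(=O)O[C@H](C)[C@H]2C
F4 | step 7 | (3R,4S,3'R,4'S)-7,7'-methylenebis(6,8-dihydroxy-3,4,5-trimethylisochroman-1-one) | Oc1c(C)c2c(c(O)c1Cc1c(O)c(C)c3c(c1O)C(=O)O[C@H](C)[C@H]3C)C(=O)O[C@H](C)[C@H]2C
F5 | step 8 | (3R,4S)-6,8-bis(methoxymethoxy)-3,4,5-trimethylisochroman-1-ol (C1 anomers) | COCOc1c(C)c2c(c(OCOC)c1)C(O)O[C@H](C)[C@H]2C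
F6 | step 8 | (3R,4S)-6-hydroxy-3,4,5-trimethyl-3,4-dihydroisochromen-8-one | CC1=C2C(=CO[C@H](C)[C@H]2C)C(=O)C=C1O
F7 | step 8 | (3R,4S)-7-[(dimethylamino)methyl]-6,8-dihydroxy-3,4,5-trimethylisochroman-1-one | CN(C)Cc1c(O)c(C)c2c(c1O)C(=O)O[C@H](C)[C@H]2C
F8 | step 3 | methyl 2,4-bis(benzyloxy)-5-bromo-6-ethylbenzoate | CCc1c(Br)c(OCc2ccccc2)cc(OCc2ccccc2)c1C(=O)OC
F9 | step 3 | methyl 2,4-bis(benzyloxy)-6-ethyl-5-methylbenzoate | CCc1c(C)c(OCc2ccccc2)cc(OCc2ccccc2)c1C(=O)OC
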